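**Retrosynthetic overview**
1. α-Onocerin ⇒ C2-symmetric bis(8-oxodecalin) diketone diol by double carbonyl methylenation (last step).
2. Diketone ⇒ acyclic bis[(S)-epoxide] bis[(Z)-enol silane]; rings A then B close on each side in one bidirectional epoxide-initiated cation–olefin tetracyclization.
3. Central C11–C12 bond ⇒ oxidative dimerization of a (Z)-siloxyallyl anion made from an acylsilane and vinyllithium (Brook rearrangement).
4. Acylsilane ⇒ (S)-6,7-epoxygeranyl chloride + the enolate of acetyltrimethylsilane.
5. All stereochemistry ⇒ one organocatalytic (chiral ketone/dioxirane) epoxidation of achiral geranyl chloride.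

Assumption: the L-fructose-derived (ent-)Shi ketone is bought as a catalyst and is not counted as a starting material; vinyllithium is made in situ from commercial vinyl bromide.

**Step 1**
Reactants: 1, geranyl chloride
Product: 2, (S)-6,7-epoxygeranyl chloride
Conditions: ent-Shi ketone (30 mol %), Oxone, K2CO3, Bu4NHSO4, MeCN–DMM / aq. borate–EDTA buffer (pH 10.5), −5 to 0 °C
Reagents that add atoms: Oxone (potassium peroxymonosulfate), OOS(=O)(=O)[O-].[K+]
Why: Shi asymmetric epoxidation; the chiral dioxirane attacks only the electron-rich 6,7-alkene (the 2,3-alkene is deactivated by the allylic chloride) and the L-fructose-derived ketone delivers oxygen to the face that gives the (S)-epoxide (about 90% ee expected), allylic chlorides being tolerated under these cold buffered conditions.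

**Step 2**
Reactants: 2, (S)-6,7-epoxygeranyl chloride; 3, acetyltrimethylsilane
Product: 4, (4E)-7-[(2S)-3,3-dimethyloxiran-2-yl]-5-methyl-1-(trimethylsilyl)hept-4-en-1-one
Conditions: 3 (1.3 equiv), LDA, THF, −78 °C; then 2, NaI (cat.), DMPU, −78 → −10 °C
Reagents that add atoms: none beyond reactant 3
Why: SN2 alkylation of the lithium enolate of the acylsilane at the primary allylic carbon (in situ Finkelstein activation), which keeps the E-alkene and leaves the hindered trisubstituted epoxide untouched at low temperature.

**Step 3**
Reactants: 4 (2 equiv); 5, vinyllithium (2 equiv)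
Product: 6, (1Z,5Z)-1,6-bis{(3E)-6-[(2S)-3,3-dimethyloxiran-2-yl]-4-methylhex-3-en-1-yl}-1,6-bis(trimethylsilyloxy)hexa-1,5-diene
Conditions: 5 (from vinyl bromide, t-BuLi), Et2O–THF, −78 → −40 °C; then I2 (0.5 equiv), −78 °C; non-aqueous work-up
Reagents that add atoms: none beyond reactant 5 (I2 is only the oxidant)
Why: Carbonyl addition, then 1,2-Brook rearrangement gives the internally chelated (Z)-siloxyallyllithium, which iodine couples tail-to-tail at its γ-carbons (four-component coupling) to form the central C–C bond with both enol ethers Z; the statistical dimerization also sends most of the minor epoxide enantiomer into a separable meso diastereomer.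

**Step 4**
Reactants: 6
Product: 7, 1,2-bis[(1R,4aR,6S,8aS)-6-hydroxy-5,5,8a-trimethyl-2-oxodecahydronaphthalen-1-yl]ethane (α-onocerin with both C=CH2 replaced by C=O; each half 3β-OH, 5α-H, 9α-H, 10β-Me)
Conditions: TMSNTf2 (10 mol %), 2,6-di-tert-butyl-4-methylpyridine (5 mol %), CH2Cl2 (0.01 M), −78 → −40 °C; then 1 M HCl, THF, 0 °C
Reagents that add atoms: none (catalytic silyl source; acid work-up removes the two O–SiMe3 groups)
Why: Proposed new method: a catalytic silyl-transfer-relay, bidirectional epoxy-polyene tetracyclization, in which Me3Si+ silylates an epoxide oxygen, the 6,7-alkene opens the activated epoxide anti at its tertiary carbon through a chair–chair array, the (Z)-enol silane terminates the cascade, and the resulting silyloxocarbenium ion passes its Me3Si+ to the next epoxide so that a substoichiometric initiator turns over; the closest known chemistry is stoichiometric MeAlCl2-promoted epoxide-initiated cation–olefin cyclization terminated by silyl enol ethers and TMSNTf2-catalysed Mukaiyama-type silyl transfer; the (S)-epoxide sets 3β-O, 5α-H and 10β-Me on each side, and the Z-enol geometry sets 9α-H (C9 can also equilibrate to this equatorial isomer because it is α to the new ketone).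

**Step 5**
Reactants: 7
Product: 8, α-onocerin
Conditions: Zn, CH2Br2, TiCl4, THF–CH2Cl2, 0 °C → rt (excess reagent)
Reagents that add atoms: dibromomethane, BrCBr
Why: Takai–Lombardo methylenation converts both hindered, enolizable C8 ketones into exocyclic methylenes under non-basic conditions, so C9 is not epimerized, the 1,6-diketone cannot undergo aldol closure, and the free secondary alcohols are tolerated; crystallization removes the meso diastereomer.

**Compound list**
1 | geranyl chloride, (2E)-1-chloro-3,7-dimethylocta-2,6-diene | ClC/C=C(\C)CCC=C(C)C | starting material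
2 | (S)-6,7-epoxygeranyl chloride, (3S)-3-[(3E)-5-chloro-3-methylpent-3-en-1-yl]-2,2-dimethyloxirane | ClC/C=C(\C)CC[C@@H]1OC1(C)C | intermediate
3 | acetyltrimethylsilane | CC(=O)[Si](C)(C)C | starting material
4 | (4E)-7-[(2S)-3,3-dimethyloxiran-2-yl]-5-methyl-1-(trimethylsilyl)hept-4-en-1-one | C[Si](C)(C)C(=O)CC/C=C(\C)CC[C@@H]1OC1(C)C | intermediate
5 | vinyllithium (in situ from vinyl bromide) | [Li]C=C | starting material
6 | (1Z,5Z)-1,6-bis{(3E)-6-[(2S)-3,3-dimethyloxiran-2-yl]-4-methylhex-3-en-1-yl}-1,6-bis(trimethylsilyloxy)hexa-1,5-diene | CC1(C)O[C@H]1CC/C(C)=C/CC/C(O[Si](C)(C)C)=C/CC/C=C(O[Si](C)(C)C)/CC/C=C(\C)CC[C@@H]1OC1(C)C | intermediate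
7 | 1,2-bis[(1R,4aR,6S,8aS)-6-hydroxy-5,5,8a-trimethyl-2-oxodecahydronaphthalen-1-yl]ethane | O=C1CC[C@H]2C(C)(C)[C@@H](O)CC[C@]2(C)[C@H]1CC[C@H]1C(=O)CC[C@H]2C(C)(C)[C@@H](O)CC[C@]12C | intermediate
8 | α-onocerin, each half (1S,4aR,6S,8aR) = 3β-OH, 5α-H, 9α-H, 10β-Me | C=C1CC[C@H]2C(C)(C)[C@@H](O)CC[C@]2(C)[C@H]1CC[C@H]1C(=C)CC[C@H]2C(C)(C)[C@@H](O)CC[C@]12C | target

**Step count**
Total steps: 5. Longest linear sequence: 5.

**Three steps most likely to fail**
- **Step 4 (proposed new step).** Risks are epoxide-to-ketone rearrangement, interrupted cyclization, protodesilylation of the enol silane, and catalyst sequestration by the product ketones. Fallback (known chemistry, different terminator): convert 6 to the bis(enol triflate) (MeLi, then PhNTf2), couple with Me3SiCH2MgCl under Pd(PPh3)4 to the bis(allylsilane), and cyclize with stoichiometric MeAlCl2 in CH2Cl2 at −94 °C. The allylsilane-terminated tetracyclization gives 8 directly, so step 5 is dropped (6 steps in total).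
- **Step 3.** Risks are enolization instead of addition, incomplete Brook rearrangement, α/γ scrambling in the iodine coupling, and loss of the labile bis-TMS enol ether. Fallback: bypass the acylsilane by alkylating 2 with the lithium enolate of N-methoxy-N-methylacetamide, adding vinylmagnesium bromide to give the vinyl ketone, and forming the central bond by SmI2-mediated reductive β,β′-dimerization with Me3SiCl trapping. Enol geometry is then less controlled, but C9 is corrected by equilibration after cyclization.
- **Step 1.** Risks are partial hydrolysis of the allylic chloride in the basic aqueous medium and lower ee or regioselectivity than expected. Fallback: run the same organocatalytic epoxidation on geranyl acetate, then K2CO3/MeOH and MsCl/Et3N followed by LiBr to give (S)-6,7-epoxygeranyl bromide, and use that in step 2 (two extra steps).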